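## Retrosynthetic overview

1. Target 39 ⇐ acetonide hydrolysis, C3 oxidation and desilylation of macrolactone 36. The only ring of the target, the 14-membered lactone, is closed once, by lactonisation of seco acid 34 (C13–O to C1); a temporary dioxolane masks the C4 diol.
2. Seco acid 34 ⇐ Stille coupling at C10–C11 of 2-bromoalkene 24 with alkenylstannane 31 (from propargyl alcohol; C13 set by Et2Zn/(−)-MIB).
3. 24 ⇐ key C2–C3 bond: intermolecular Evans syn-aldol of propionimide 1 with the α-quaternary aldehyde 21 (sets C2; the C3 carbinol is oxidised later).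
4. 21 ⇐ Sharpless epoxidation (sets C4) of 2-methylidene alcohol 15, then hydrolysis that keeps the two CH2O arms different.
5. 15 ⇐ phosphonoacetate/formaldehyde homologation of allylic bromide 10 ⇐ E-selective Wittig ⇐ Evans alkylation of 1 with 2,3-dibromopropene (sets C8).

Position labels C1–C13 use macrolide numbering: C1 lactone C=O, C2 CH(Me), C3 ketone, C4 C(OH)(CH2OH), C5 CH2, C6=C7, C8 CH(Me), C9 CH2, C10(=CH2), C11=C12, C13 CH(Et)O.

Assumption: the C2 configuration set in the aldol is retained kinetically in the β-keto lactone under the buffered oxidation and mild acid of the last two steps. Catalysts, bases and solvents carry no compound number.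

## Route

Step 1
Reactants: 1 (4R)-4-benzyl-3-propanoyl-1,3-oxazolidin-2-one; 2 2,3-dibromoprop-1-ene
Product: 4 (4R)-4-benzyl-3-[(2S)-4-bromo-2-methylpent-4-enoyl]-1,3-oxazolidin-2-one, via sodium Z-enolate of the imide 3 (not isolated)
Conditions: NaN(SiMe3)2, THF, −78 °C; then 2, −78 → −45 °C
Reagents that add atoms: none
Why: Evans asymmetric alkylation, in which the chelated Z-enolate is attacked by the allylic CH2Br (SN2) on the face opposite the benzyl group, setting the (S)-methyl centre (future C8) while the vinylic bromide stays inert.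

Step 2
Reactants: 4 (4R)-4-benzyl-3-[(2S)-4-bromo-2-methylpent-4-enoyl]-1,3-oxazolidin-2-one
Product: 5 (2S)-4-bromo-2-methylpent-4-en-1-ol
Conditions: LiBH4, MeOH (1 equiv), THF, 0 °C
Reagents that add atoms: none
Why: Reductive cleavage of the acyl oxazolidinone by hydride attack at the exocyclic carbonyl, which does not enolise the α-centre and returns the auxiliary.

Step 3
Reactants: 5 (2S)-4-bromo-2-methylpent-4-en-1-ol; 6 ethyl 2-(triphenyl-λ5-phosphanylidene)propanoate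
Product: 8 ethyl (2E,4S)-6-bromo-2,4-dimethylhepta-2,6-dienoate, via (2S)-4-bromo-2-methylpent-4-enal 7 (not isolated)
Conditions: DMP, NaHCO3, CH2Cl2, 0 → 23 °C; filter; then 6, CH2Cl2, 40 °C
Reagents that add atoms: none
Why: Dess–Martin oxidation followed at once by Wittig olefination with the stabilised α-methyl ylide gives the E-trisubstituted enoate (C6=C7) before the α-branched aldehyde can epimerise.

Step 4
Reactants: 8 ethyl (2E,4S)-6-bromo-2,4-dimethylhepta-2,6-dienoate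
Product: 9 (2E,4S)-6-bromo-2,4-dimethylhepta-2,6-dien-1-ol
Conditions: i-Bu2AlH, CH2Cl2, −78 °C; aq. potassium sodium tartrate
Reagents that add atoms: none
Why: 1,2-Reduction of the enoate by the aluminium hydride gives the allylic alcohol without touching the alkenes or the vinyl bromide.

Step 5
Reactants: 9 (2E,4S)-6-bromo-2,4-dimethylhepta-2,6-dien-1-ol
Product: 10 (4S,5E)-2,7-dibromo-4,6-dimethylhepta-1,5-diene
Conditions: CBr4, PPh3, CH2Cl2, 0 °C
Reagents that add atoms: carbon tetrabromide, BrC(Br)(Br)Br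
Why: Appel bromination proceeds by SN2 displacement of the oxyphosphonium at the primary carbon, so the allylic system is neither transposed nor isomerised.

Step 6
Reactants: 10 (4S,5E)-2,7-dibromo-4,6-dimethylhepta-1,5-diene; 11 triethyl phosphonoacetate
Product: 13 ethyl (4E,6S)-8-bromo-2-(diethoxyphosphoryl)-4,6-dimethylnona-4,8-dienoate (both C2 epimers), via sodium phosphonoacetate carbanion 12 (not isolated)
Conditions: 11 (1.5 equiv), NaH, THF/DMF, 0 °C; then 10, 0 → 23 °C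
Reagents that add atoms: none
Why: SN2 C-alkylation of the stabilised carbanion at the primary allylic bromide forms C4–C5; excess nucleophile suppresses dialkylation and the new centre is erased in the next step.

Step 7
Reactants: 13 ethyl (4E,6S)-8-bromo-2-(diethoxyphosphoryl)-4,6-dimethylnona-4,8-dienoate
Product: 14 ethyl (4E,6S)-8-bromo-4,6-dimethyl-2-methylidenenona-4,8-dienoate
Conditions: 37% aq. HCHO, K2CO3, THF/H2O, 23 → 40 °C
Reagents that add atoms: formaldehyde, C=O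
Why: Horner–Wadsworth–Emmons olefination with formaldehyde turns the α-substituted phosphonoacetate into the 2-substituted acrylate.

Step 8
Reactants: 14 ethyl (4E,6S)-8-bromo-4,6-dimethyl-2-methylidenenona-4,8-dienoate
Product: 15 (4E,6S)-8-bromo-4,6-dimethyl-2-methylidenenona-4,8-dien-1-ol
Conditions: i-Bu2AlH, CH2Cl2, −78 °C; aq. potassium sodium tartrate
Reagents that add atoms: none
Why: 1,2-Reduction of the acrylate gives the 1,1-disubstituted allylic alcohol needed for a hydroxyl-directed epoxidation.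

Step 9
Reactants: 15 (4E,6S)-8-bromo-4,6-dimethyl-2-methylidenenona-4,8-dien-1-ol
Product: 16 {(2S)-2-[(2E,4S)-6-bromo-2,4-dimethylhepta-2,6-dien-1-yl]oxiran-2-yl}methanol
Conditions: Ti(OiPr)4 (10 mol%), L-(+)-diethyl tartrate (12 mol%), t-BuOOH, 4 Å MS, CH2Cl2, −20 °C
Reagents that add atoms: tert-butyl hydroperoxide, CC(C)(C)OO
Why: Sharpless asymmetric epoxidation touches only the allylic-alcohol alkene, and L-(+)-tartrate delivers oxygen in the sense that gives the (S)-oxirane (as for (S)-2-methylglycidol), which sets the quaternary carbon C4.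

Step 10
Reactants: 16 {(2S)-2-[(2E,4S)-6-bromo-2,4-dimethylhepta-2,6-dien-1-yl]oxiran-2-yl}methanol
Product: 17 (2R)-2-[(2E,4S)-6-bromo-2,4-dimethylhepta-2,6-dien-1-yl]-2-{[(4-methoxyphenyl)methoxy]methyl}oxirane
Conditions: NaH, 4-MeOC6H4CH2Cl, Bu4NI (cat.), THF/DMF, 0 °C
Reagents that add atoms: 4-methoxybenzyl chloride, COc1ccc(CCl)cc1
Why: Williamson etherification at 0 °C caps the alkoxide faster than it can attack the fully substituted oxirane carbon, so C4 is untouched (the descriptor changes only through CIP priorities).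

Step 11
Reactants: 17 (2R)-2-[(2E,4S)-6-bromo-2,4-dimethylhepta-2,6-dien-1-yl]-2-{[(4-methoxyphenyl)methoxy]methyl}oxirane
Product: 18 (2R,4E,6S)-8-bromo-2-{[(4-methoxyphenyl)methoxy]methyl}-4,6-dimethylnona-4,8-diene-1,2-diol
Conditions: KOH, DMSO/H2O (4:1), 70 °C
Reagents that add atoms: water, O
Why: Base-mediated epoxide hydrolysis is an SN2 attack of hydroxide at the unsubstituted CH2, so the C4–O bond is never broken and the two CH2O arms stay different (free OH versus PMB ether).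

Step 12
Reactants: 18 (2R,4E,6S)-8-bromo-2-{[(4-methoxyphenyl)methoxy]methyl}-4,6-dimethylnona-4,8-diene-1,2-diol
Product: 19 (4S)-4-[(2E,4S)-6-bromo-2,4-dimethylhepta-2,6-dien-1-yl]-4-{[(4-methoxyphenyl)methoxy]methyl}-2,2-dimethyl-1,3-dioxolane
Conditions: Me2C(OMe)2, PPTS (cat.), CH2Cl2, 23 °C
Reagents that add atoms: 2,2-dimethoxypropane, COC(C)(C)OC
Why: Acid-catalysed transketalisation closes the five-membered acetonide over the tertiary/primary 1,2-diol.

Step 13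
Reactants: 19 (4S)-4-[(2E,4S)-6-bromo-2,4-dimethylhepta-2,6-dien-1-yl]-4-{[(4-methoxyphenyl)methoxy]methyl}-2,2-dimethyl-1,3-dioxolane
Product: 20 {(4S)-4-[(2E,4S)-6-bromo-2,4-dimethylhepta-2,6-dien-1-yl]-2,2-dimethyl-1,3-dioxolan-4-yl}methanol
Conditions: DDQ, CH2Cl2/pH 7 buffer (10:1), 0 °C
Reagents that add atoms: none
Why: Oxidative PMB-ether cleavage by benzylic hydride abstraction leaves the acetonide, the isolated alkenes and the vinyl bromide intact.

Step 14
Reactants: 20 {(4S)-4-[(2E,4S)-6-bromo-2,4-dimethylhepta-2,6-dien-1-yl]-2,2-dimethyl-1,3-dioxolan-4-yl}methanol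
Product: 21 (4R)-4-[(2E,4S)-6-bromo-2,4-dimethylhepta-2,6-dien-1-yl]-2,2-dimethyl-1,3-dioxolane-4-carbaldehyde
Conditions: DMP, NaHCO3, CH2Cl2, 23 °C
Reagents that add atoms: none
Why: Dess–Martin oxidation gives an aldehyde (future C3) with no α-hydrogen, so the C4 centre cannot epimerise.

Step 15
Reactants: 1 (4R)-4-benzyl-3-propanoyl-1,3-oxazolidin-2-one; 21 (4R)-4-[(2E,4S)-6-bromo-2,4-dimethylhepta-2,6-dien-1-yl]-2,2-dimethyl-1,3-dioxolane-4-carbaldehyde
Product: 23 (4R)-4-benzyl-3-[(2R,3R)-3-{(4R)-4-[(2E,4S)-6-bromo-2,4-dimethylhepta-2,6-dien-1-yl]-2,2-dimethyl-1,3-dioxolan-4-yl}-3-hydroxy-2-methylpropanoyl]-1,3-oxazolidin-2-one, via dibutylboron Z-enolate of the imide 22 (not isolated)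
Conditions: 1 (1.3 equiv), Bu2BOTf, i-Pr2NEt, CH2Cl2, −78 → 0 °C; then 21, −78 → 0 °C; pH 7 buffer/MeOH/30% H2O2, 0 °C
Reagents that add atoms: none
Why: Evans syn-aldol through a Zimmerman–Traxler chair of the Z boron enolate forms C2–C3 with the auxiliary fixing C2 as R and the C3 carbinol syn (C3 is oxidised later).

Step 16
Reactants: 23 (4R)-4-benzyl-3-[(2R,3R)-3-{(4R)-4-[(2E,4S)-6-bromo-2,4-dimethylhepta-2,6-dien-1-yl]-2,2-dimethyl-1,3-dioxolan-4-yl}-3-hydroxy-2-methylpropanoyl]-1,3-oxazolidin-2-one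
Product: 24 (4R)-4-benzyl-3-[(2R,3R)-3-{(4R)-4-[(2E,4S)-6-bromo-2,4-dimethylhepta-2,6-dien-1-yl]-2,2-dimethyl-1,3-dioxolan-4-yl}-2-methyl-3-[(triethylsilyl)oxy]propanoyl]-1,3-oxazolidin-2-one
Conditions: Et3SiOTf, 2,6-lutidine, CH2Cl2, −78 → 0 °C
Reagents that add atoms: triethylsilyl trifluoromethanesulfonate, CC[Si](CC)(CC)OS(=O)(=O)C(F)(F)F
Why: Silylation with the silyl triflate caps the hindered C3 hydroxyl as a TES ether that can later be removed with fluoride while the ketal stays.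

Step 17
Reactants: 25 prop-2-yn-1-ol
Product: 27 (2E)-3-iodo-2-methylprop-2-en-1-ol, via dimethylalkenylalane 26 (not isolated)
Conditions: AlMe3, Cp2ZrCl2 (25 mol%), CH2Cl2, 0 → 23 °C; then I2, THF, −30 → 0 °C; aq. K2CO3
Reagents that add atoms: trimethylaluminium, C[Al](C)C; iodine, II
Why: Negishi zirconium-catalysed carboalumination adds Me and Al syn across the alkyne with Al on the terminal carbon, and iodinolysis with retention gives the E-iodide (C11=C12).

Step 18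
Reactants: 27 (2E)-3-iodo-2-methylprop-2-en-1-ol
Product: 28 (2E)-3-iodo-2-methylprop-2-enal
Conditions: MnO2, CH2Cl2, 23 °C
Reagents that add atoms: none
Why: MnO2 oxidises the allylic alcohol selectively to the enal without touching the alkenyl iodide or its geometry.

Step 19
Reactants: 28 (2E)-3-iodo-2-methylprop-2-enal
Product: 29 (1E,3S)-1-iodo-2-methylpent-1-en-3-ol
Conditions: Et2Zn, (−)-MIB (4 mol%), hexanes/toluene, 0 °C; aq. NH4Cl
Reagents that add atoms: diethylzinc, CC[Zn]CC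
Why: Amino-alcohol-catalysed enantioselective ethylzinc addition with (−)-MIB gives the (S)-carbinol (same facial sense as with benzaldehyde), setting C13.

Step 20
Reactants: 29 (1E,3S)-1-iodo-2-methylpent-1-en-3-ol
Product: 31 (1E,3S)-2-methyl-1-(tributylstannyl)pent-1-en-3-ol, via dilithiated alkenyl alkoxide 30 (not isolated)
Conditions: t-BuLi (3.2 equiv), Et2O, −78 °C; then Bu3SnCl, −78 → 0 °C
Reagents that add atoms: tributyltin chloride, CCCC[Sn](Cl)(CCCC)CCCC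
Why: O-deprotonation and iodine–lithium exchange with retention of alkene geometry, then C-stannylation, give the E-alkenylstannane.

Step 21
Reactants: 24 (4R)-4-benzyl-3-[(2R,3R)-3-{(4R)-4-[(2E,4S)-6-bromo-2,4-dimethylhepta-2,6-dien-1-yl]-2,2-dimethyl-1,3-dioxolan-4-yl}-2-methyl-3-[(triethylsilyl)oxy]propanoyl]-1,3-oxazolidin-2-one; 31 (1E,3S)-2-methyl-1-(tributylstannyl)pent-1-en-3-ol
Product: 32 (4R)-4-benzyl-3-[(2R,3R)-3-{(4R)-4-[(2E,4S,7E,9S)-9-hydroxy-2,4,8-trimethyl-6-methylideneundeca-2,7-dien-1-yl]-2,2-dimethyl-1,3-dioxolan-4-yl}-2-methyl-3-[(triethylsilyl)oxy]propanoyl]-1,3-oxazolidin-2-one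
Conditions: Pd2(dba)3 (5 mol%), AsPh3 (20 mol%), CuI (10 mol%), NMP, 45 °C
Reagents that add atoms: none
Why: Stille cross-coupling (oxidative addition of zerovalent palladium into the 2-bromoalkene, stereoretentive transmetalation from tin) forms C10–C11 and the 2-substituted E-diene under neutral conditions tolerated by the free hydroxyl, imide, silyl ether and ketal.

Step 22
Reactants: 32 (4R)-4-benzyl-3-[(2R,3R)-3-{(4R)-4-[(2E,4S,7E,9S)-9-hydroxy-2,4,8-trimethyl-6-methylideneundeca-2,7-dien-1-yl]-2,2-dimethyl-1,3-dioxolan-4-yl}-2-methyl-3-[(triethylsilyl)oxy]propanoyl]-1,3-oxazolidin-2-one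
Product: 34 (2R,3R)-3-{(4R)-4-[(2E,4S,7E,9S)-9-hydroxy-2,4,8-trimethyl-6-methylideneundeca-2,7-dien-1-yl]-2,2-dimethyl-1,3-dioxolan-4-yl}-2-methyl-3-[(triethylsilyl)oxy]propanoic acid, via peroxy acid 33 (not isolated)
Conditions: LiOH, 30% H2O2, THF/H2O (3:1), 0 °C; then aq. Na2SO3; 1 M HCl to pH 4, 0 °C
Reagents that add atoms: hydrogen peroxide, OO
Why: Hydroperoxide attacks the exocyclic imide carbonyl selectively (auxiliary hydrolysis without C2 epimerisation) and sulfite reduces the peroxy acid to the seco acid.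

Step 23
Reactants: 34 (2R,3R)-3-{(4R)-4-[(2E,4S,7E,9S)-9-hydroxy-2,4,8-trimethyl-6-methylideneundeca-2,7-dien-1-yl]-2,2-dimethyl-1,3-dioxolan-4-yl}-2-methyl-3-[(triethylsilyl)oxy]propanoic acid
Product: 36 (3R,4R,5R,7E,9S,12E,14S)-14-ethyl-3,7,9,13-tetramethyl-11-methylidene-4-[(triethylsilyl)oxy]-1-oxacyclotetradeca-7,12-dien-2-one bearing at C5 a spiro 2,2-dimethyl-1,3-dioxolane (ring O on C5 plus C5-CH2-O), via mixed trichlorobenzoic anhydride 35 (not isolated)
Conditions: 2,4,6-Cl3C6H2COCl, Et3N, THF, 23 °C; then syringe-pump addition to DMAP, toluene (1 mM), 80 °C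
Reagents that add atoms: none
Why: Yamaguchi macrolactonisation closes the 14-membered ring through the only free hydroxyl (C13–OH), helped by the two trisubstituted alkenes and the diene that pre-organise the chain.

Step 24
Reactants: 36 the TES/acetonide macrolactone named in step 23
Product: 37 (3R,4R,5R,7E,9S,12E,14S)-14-ethyl-4-hydroxy-3,7,9,13-tetramethyl-11-methylidene-1-oxacyclotetradeca-7,12-dien-2-one bearing at C5 a spiro 2,2-dimethyl-1,3-dioxolane (ring O on C5 plus C5-CH2-O)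
Conditions: HF·pyridine, pyridine, THF, 0 → 23 °C
Reagents that add atoms: none
Why: Buffered fluoride desilylation frees the C3 hydroxyl while the acetonide, the lactone and the diene are untouched.

Step 25
Reactants: 37 the C3-hydroxy acetonide macrolactone named in step 24
Product: 38 (3R,5R,7E,9S,12E,14S)-14-ethyl-3,7,9,13-tetramethyl-11-methylidene-1-oxacyclotetradeca-7,12-diene-2,4-dione bearing at C5 a spiro 2,2-dimethyl-1,3-dioxolane (ring O on C5 plus C5-CH2-O)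
Conditions: DMP, NaHCO3, CH2Cl2, 0 → 23 °C
Reagents that add atoms: none
Why: Dess–Martin oxidation of the hindered C3 carbinol to the β-keto lactone runs under buffered non-basic conditions that leave the C2 centre as set.

Step 26
Reactants: 38 the 3-keto acetonide macrolactone named in step 25
Product: 39 (3R,5R,7E,9S,12E,14S)-14-ethyl-5-hydroxy-5-(hydroxymethyl)-3,7,9,13-tetramethyl-11-methylidene-1-oxacyclotetradeca-7,12-diene-2,4-dione
Conditions: AcOH/H2O (4:1), 40 °C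
Reagents that add atoms: none
Why: Mild acid-catalysed ketal hydrolysis releases the tertiary and primary hydroxyls without ionising the allylic lactone or epimerising C2.

## Compound list

1 | (4R)-4-benzyl-3-propanoyl-1,3-oxazolidin-2-one | CCC(=O)N1[C@H](Cc2ccccc2)COC1=O | starting material
2 | 2,3-dibromoprop-1-ene | C=C(Br)CBr | starting material
3 | sodium (Z)-enolate of 1 | C/C=C(\[O-])N1[C@H](Cc2ccccc2)COC1=O.[Na+] | intermediate
4 | (4R)-4-benzyl-3-[(2S)-4-bromo-2-methylpent-4-enoyl]-1,3-oxazolidin-2-one | C=C(Br)C[C@H](C)C(=O)N1[C@H](Cc2ccccc2)COC1=O | intermediate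
5 | (2S)-4-bromo-2-methylpent-4-en-1-ol | C=C(Br)C[C@H](C)CO | intermediate
6 | ethyl 2-(triphenyl-λ5-phosphanylidene)propanoate | CCOC(=O)C(C)=P(c1ccccc1)(c1ccccc1)c1ccccc1 | starting material
7 | (2S)-4-bromo-2-methylpent-4-enal | C=C(Br)C[C@H](C)C=O | intermediate
8 | ethyl (2E,4S)-6-bromo-2,4-dimethylhepta-2,6-dienoate | C=C(Br)C[C@H](C)/C=C(\C)C(=O)OCC | intermediate
9 | (2E,4S)-6-bromo-2,4-dimethylhepta-2,6-dien-1-ol | C=C(Br)C[C@H](C)/C=C(\C)CO | intermediate
10 | (4S,5E)-2,7-dibromo-4,6-dimethylhepta-1,5-diene | C=C(Br)C[C@H](C)/C=C(\C)CBr | intermediate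
11 | triethyl phosphonoacetate | CCOC(=O)CP(=O)(OCC)OCC | starting material
12 | sodium salt of the carbanion of 11 | CCOC(=O)[CH-]P(=O)(OCC)OCC.[Na+] | intermediate
13 | ethyl (4E,6S)-8-bromo-2-(diethoxyphosphoryl)-4,6-dimethylnona-4,8-dienoate (both C2 epimers) | C=C(Br)C[C@H](C)/C=C(\C)CC(C(=O)OCC)P(=O)(OCC)OCC | intermediate
14 | ethyl (4E,6S)-8-bromo-4,6-dimethyl-2-methylidenenona-4,8-dienoate | C=C(Br)C[C@H](C)/C=C(\C)CC(=C)C(=O)OCC | intermediate
15 | (4E,6S)-8-bromo-4,6-dimethyl-2-methylidenenona-4,8-dien-1-ol | C=C(Br)C[C@H](C)/C=C(\C)CC(=C)CO | intermediate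
16 | {(2S)-2-[(2E,4S)-6-bromo-2,4-dimethylhepta-2,6-dien-1-yl]oxiran-2-yl}methanol | C=C(Br)C[C@H](C)/C=C(\C)C[C@]1(CO)CO1 | intermediate
17 | (2R)-2-[(2E,4S)-6-bromo-2,4-dimethylhepta-2,6-dien-1-yl]-2-{[(4-methoxyphenyl)methoxy]methyl}oxirane | C=C(Br)C[C@H](C)/C=C(\C)C[C@]1(COCc2ccc(OC)cc2)CO1 | intermediate
18 | (2R,4E,6S)-8-bromo-2-{[(4-methoxyphenyl)methoxy]methyl}-4,6-dimethylnona-4,8-diene-1,2-diol | C=C(Br)C[C@H](C)/C=C(\C)C[C@](O)(COCc1ccc(OC)cc1)CO | intermediate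
19 | (4S)-4-[(2E,4S)-6-bromo-2,4-dimethylhepta-2,6-dien-1-yl]-4-{[(4-methoxyphenyl)methoxy]methyl}-2,2-dimethyl-1,3-dioxolane | C=C(Br)C[C@H](C)/C=C(\C)C[C@]1(COCc2ccc(OC)cc2)COC(C)(C)O1 | intermediate
20 | {(4S)-4-[(2E,4S)-6-bromo-2,4-dimethylhepta-2,6-dien-1-yl]-2,2-dimethyl-1,3-dioxolan-4-yl}methanol | C=C(Br)C[C@H](C)/C=C(\C)C[C@]1(CO)COC(C)(C)O1 | intermediate
21 | (4R)-4-[(2E,4S)-6-bromo-2,4-dimethylhepta-2,6-dien-1-yl]-2,2-dimethyl-1,3-dioxolane-4-carbaldehyde | C=C(Br)C[C@H](C)/C=C(\C)C[C@]1(C=O)COC(C)(C)O1 | intermediate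
22 | dibutylboron (Z)-enolate of 1 | C/C=C(\OB(CCCC)CCCC)N1[C@H](Cc2ccccc2)COC1=O | intermediate
23 | (4R)-4-benzyl-3-[(2R,3R)-3-{(4R)-4-[(2E,4S)-6-bromo-2,4-dimethylhepta-2,6-dien-1-yl]-2,2-dimethyl-1,3-dioxolan-4-yl}-3-hydroxy-2-methylpropanoyl]-1,3-oxazolidin-2-one | C=C(Br)C[C@H](C)/C=C(\C)C[C@]1([C@H](O)[C@@H](C)C(=O)N2[C@H](Cc3ccccc3)COC2=O)COC(C)(C)O1 | intermediate
24 | TES ether of 23: (4R)-4-benzyl-3-[(2R,3R)-3-{(4R)-4-[(2E,4S)-6-bromo-2,4-dimethylhepta-2,6-dien-1-yl]-2,2-dimethyl-1,3-dioxolan-4-yl}-2-methyl-3-[(triethylsilyl)oxy]propanoyl]-1,3-oxazolidin-2-one | C=C(Br)C[C@H](C)/C=C(\C)C[C@]1([C@H](O[Si](CC)(CC)CC)[C@@H](C)C(=O)N2[C@H](Cc3ccccc3)COC2=O)COC(C)(C)O1 | intermediate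
25 | prop-2-yn-1-ol | C#CCO | starting material
26 | dimethyl{(1E)-3-[(dimethylalumanyl)oxy]-2-methylprop-1-en-1-yl}alumane | C[Al](C)/C=C(\C)CO[Al](C)C | intermediate
27 | (2E)-3-iodo-2-methylprop-2-en-1-ol | I/C=C(\C)CO | intermediate
28 | (2E)-3-iodo-2-methylprop-2-enal | I/C=C(\C)C=O | intermediate
29 | (1E,3S)-1-iodo-2-methylpent-1-en-3-ol | I/C=C(\C)[C@H](CC)O | intermediate
30 | lithium (1E,3S)-1-lithio-2-methylpent-1-en-3-olate | [Li]/C=C(\C)[C@H](CC)O[Li] | intermediate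
31 | (1E,3S)-2-methyl-1-(tributylstannyl)pent-1-en-3-ol | CCCC[Sn](CCCC)(CCCC)/C=C(\C)[C@H](CC)O | intermediate
32 | (4R)-4-benzyl-3-[(2R,3R)-3-{(4R)-4-[(2E,4S,7E,9S)-9-hydroxy-2,4,8-trimethyl-6-methylideneundeca-2,7-dien-1-yl]-2,2-dimethyl-1,3-dioxolan-4-yl}-2-methyl-3-[(triethylsilyl)oxy]propanoyl]-1,3-oxazolidin-2-one | C=C(/C=C(\C)[C@H](CC)O)C[C@H](C)/C=C(\C)C[C@]1([C@H](O[Si](CC)(CC)CC)[C@@H](C)C(=O)N2[C@H](Cc3ccccc3)COC2=O)COC(C)(C)O1 | intermediate
33 | peroxy acid corresponding to 34 (C1 as C(=O)OOH) | C=C(/C=C(\C)[C@H](CC)O)C[C@H](C)/C=C(\C)C[C@]1([C@H](O[Si](CC)(CC)CC)[C@@H](C)C(=O)OO)COC(C)(C)O1 | intermediate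
34 | (2R,3R)-3-{(4R)-4-[(2E,4S,7E,9S)-9-hydroxy-2,4,8-trimethyl-6-methylideneundeca-2,7-dien-1-yl]-2,2-dimethyl-1,3-dioxolan-4-yl}-2-methyl-3-[(triethylsilyl)oxy]propanoic acid | C=C(/C=C(\C)[C@H](CC)O)C[C@H](C)/C=C(\C)C[C@]1([C@H](O[Si](CC)(CC)CC)[C@@H](C)C(=O)O)COC(C)(C)O1 | intermediate
35 | mixed anhydride of 34 with 2,4,6-trichlorobenzoic acid | C=C(/C=C(\C)[C@H](CC)O)C[C@H](C)/C=C(\C)C[C@]1([C@H](O[Si](CC)(CC)CC)[C@@H](C)C(=O)OC(=O)c2c(Cl)cc(Cl)cc2Cl)COC(C)(C)O1 | intermediate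
36 | (3R,4R,5R,7E,9S,12E,14S)-14-ethyl-3,7,9,13-tetramethyl-11-methylidene-4-[(triethylsilyl)oxy]-1-oxacyclotetradeca-7,12-dien-2-one with a spiro 2,2-dimethyl-1,3-dioxolane at C5 | C=C1/C=C(\C)[C@H](CC)OC(=O)[C@H](C)[C@@H](O[Si](CC)(CC)CC)[C@]2(COC(C)(C)O2)C/C(C)=C/[C@@H](C)C1 | intermediate
37 | (3R,4R,5R,7E,9S,12E,14S)-14-ethyl-4-hydroxy-3,7,9,13-tetramethyl-11-methylidene-1-oxacyclotetradeca-7,12-dien-2-one with a spiro 2,2-dimethyl-1,3-dioxolane at C5 | C=C1/C=C(\C)[C@H](CC)OC(=O)[C@H](C)[C@@H](O)[C@]2(COC(C)(C)O2)C/C(C)=C/[C@@H](C)C1 | intermediate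
38 | (3R,5R,7E,9S,12E,14S)-14-ethyl-3,7,9,13-tetramethyl-11-methylidene-1-oxacyclotetradeca-7,12-diene-2,4-dione with a spiro 2,2-dimethyl-1,3-dioxolane at C5 | C=C1/C=C(\C)[C@H](CC)OC(=O)[C@H](C)C(=O)[C@]2(COC(C)(C)O2)C/C(C)=C/[C@@H](C)C1 | intermediate
39 | (3R,5R,7E,9S,12E,14S)-14-ethyl-5-hydroxy-5-(hydroxymethyl)-3,7,9,13-tetramethyl-11-methylidene-1-oxacyclotetradeca-7,12-diene-2,4-dione | C=C1/C=C(\C)[C@H](CC)OC(=O)[C@H](C)C(=O)[C@](O)(CO)C/C(C)=C/[C@@H](C)C1 | target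

## Step count and risks

Total steps: 26 (22 on the main line, 4 for stannane 31). Longest linear sequence: 22 steps (steps 1–16 and 21–26, from 1 to 39).

Risk 1, step 11 (epoxide hydrolysis). Hydroxide attack on the 2,2-disubstituted oxirane may be slow, and any erosion at C4 in steps 10–11 cannot be corrected later. The fallback sets out from 15 and comes back at 20. Epoxidise 15 with D-(−)-diethyl tartrate instead to get the opposite oxirane {(2R)-2-[(2E,4S)-6-bromo-2,4-dimethylhepta-2,6-dien-1-yl]oxiran-2-yl}methanol F1. Open it at the CH2 terminus with pivalic acid and stoichiometric Ti(OiPr)4 (nucleophile delivered inside the titanium alkoxide chelate) to give (2R,4E,6S)-8-bromo-2-hydroxy-2-(hydroxymethyl)-4,6-dimethylnona-4,8-dien-1-yl 2,2-dimethylpropanoate F2. Ketalise the free tertiary/primary diol at once (Me2C(OMe)2, PPTS) to {(4R)-4-[(2E,4S)-6-bromo-2,4-dimethylhepta-2,6-dien-1-yl]-2,2-dimethyl-1,3-dioxolan-4-yl}methyl 2,2-dimethylpropanoate F3. Reduce the pivalate with i-Bu2AlH at −78 °C. Because both the oxirane configuration and the roles of the two CH2O arms are reversed relative to the main line, this gives 20 itself.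

Risk 2, step 23 (macrolactonisation). The acid is hindered at C2/C3 and oligomers or β-elimination of the silyloxy group may compete. The fallback sets out from 24 and comes back at 36, closing the ring by C–C coupling instead of C–O. Cleave the auxiliary of 24 (LiOH, H2O2; Na2SO3) to (2R,3R)-3-{(4R)-4-[(2E,4S)-6-bromo-2,4-dimethylhepta-2,6-dien-1-yl]-2,2-dimethyl-1,3-dioxolan-4-yl}-2-methyl-3-[(triethylsilyl)oxy]propanoic acid F4. Esterify it intermolecularly with stannane 31 (2,4,6-Cl3C6H2COCl, Et3N, DMAP, toluene, 23 °C) to the (1E,3S)-2-methyl-1-(tributylstannyl)pent-1-en-3-yl ester of that acid F5. Cyclise F5 by intramolecular Stille coupling at C10–C11 (Pd2(dba)3, AsPh3, DMF, 1 mM, 45 °C), which gives 36.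

Risk 3, step 26 (final ketal hydrolysis). The acetonide sits next to the C3 ketone and is slow to hydrolyse, while the product holds an acid-sensitive allylic lactone and an epimerisable C2. The fallback sets out from 36 and comes back at 39, removing the ketal before the ketone exists and ending with fluoride. Treat 36 with AcOH/H2O/THF (3:1:1, 40 °C) to remove acetonide and TES together, giving (3R,4R,5R,7E,9S,12E,14S)-14-ethyl-4,5-dihydroxy-5-(hydroxymethyl)-3,7,9,13-tetramethyl-11-methylidene-1-oxacyclotetradeca-7,12-dien-2-one F6. Silylate only the primary hydroxyl (t-BuMe2SiCl, imidazole, CH2Cl2, 0 °C) to the 5-{[tert-butyl(dimethyl)silyl]oxymethyl} 4,5-diol F7. Oxidise the secondary C3 carbinol with IBX in DMSO (which does not cleave the glycol) to (3R,5R,7E,9S,12E,14S)-5-({[tert-butyl(dimethyl)silyl]oxy}methyl)-14-ethyl-5-hydroxy-3,7,9,13-tetramethyl-11-methylidene-1-oxacyclotetradeca-7,12-diene-2,4-dione F8. Desilylate with HF·pyridine/pyridine in THF to 39.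

## Further compounds

F1 | step 11 | {(2R)-2-[(2E,4S)-6-bromo-2,4-dimethylhepta-2,6-dien-1-yl]oxiran-2-yl}methanol | C=C(Br)C[C@H](C)/C=C(\C)C[C@@]1(CO)CO1
F2 | step 11 | (2R,4E,6S)-8-bromo-2-hydroxy-2-(hydroxymethyl)-4,6-dimethylnona-4,8-dien-1-yl 2,2-dimethylpropanoate | C=C(Br)C[C@H](C)/C=C(\C)C[C@@](O)(CO)COC(=O)C(C)(C)C
F3 | step 11 | {(4R)-4-[(2E,4S)-6-bromo-2,4-dimethylhepta-2,6-dien-1-yl]-2,2-dimethyl-1,3-dioxolan-4-yl}methyl 2,2-dimethylpropanoate | C=C(Br)C[C@H](C)/C=C(\C)C[C@]1(COC(=O)C(C)(C)C)COC(C)(C)O1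
F4 | step 23 | (2R,3R)-3-{(4R)-4-[(2E,4S)-6-bromo-2,4-dimethylhepta-2,6-dien-1-yl]-2,2-dimethyl-1,3-dioxolan-4-yl}-2-methyl-3-[(triethylsilyl)oxy]propanoic acid | C=C(Br)C[C@H](C)/C=C(\C)C[C@]1([C@H](O[Si](CC)(CC)CC)[C@@H](C)C(=O)O)COC(C)(C)O1
F5 | step 23 | (1E,3S)-2-methyl-1-(tributylstannyl)pent-1-en-3-yl (2R,3R)-3-{(4R)-4-[(2E,4S)-6-bromo-2,4-dimethylhepta-2,6-dien-1-yl]-2,2-dimethyl-1,3-dioxolan-4-yl}-2-methyl-3-[(triethylsilyl)oxy]propanoate | C=C(Br)C[C@H](C)/C=C(\C)C[C@]1([C@H](O[Si](CC)(CC)CC)[C@@H](C)C(=O)O[C@@H](CC)/C(C)=C/[Sn](CCCC)(CCCC)CCCC)COC(C)(C)O1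
F6 | step 26 | (3R,4R,5R,7E,9S,12E,14S)-14-ethyl-4,5-dihydroxy-5-(hydroxymethyl)-3,7,9,13-tetramethyl-11-methylidene-1-oxacyclotetradeca-7,12-dien-2-one | C=C1/C=C(\C)[C@H](CC)OC(=O)[C@H](C)[C@@H](O)[C@](O)(CO)C/C(C)=C/[C@@H](C)C1
F7 | step 26 | (3R,4R,5R,7E,9S,12E,14S)-5-({[tert-butyl(dimethyl)silyl]oxy}methyl)-14-ethyl-4,5-dihydroxy-3,7,9,13-tetramethyl-11-methylidene-1-oxacyclotetradeca-7,12-dien-2-one | C=C1/C=C(\C)[C@H](CC)OC(=O)[C@H](C)[C@@H](O)[C@](O)(CO[Si](C)(C)C(C)(C)C)C/C(C)=C/[C@@H](C)C1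
F8 | step 26 | (3R,5R,7E,9S,12E,14S)-5-({[tert-butyl(dimethyl)silyl]oxy}methyl)-14-ethyl-5-hydroxy-3,7,9,13-tetramethyl-11-methylidene-1-oxacyclotetradeca-7,12-diene-2,4-dione | C=C1/C=C(\C)[C@H](CC)OC(=O)[C@H](C)C(=O)[C@](O)(CO[Si](C)(C)C(C)(C)C)C/C(C)=C/[C@@H](C)C1
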